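**Retrosynthetic overview**

1. Labels and feature: ring A is the guaiacyl ring on C7'', ring B the aryl ring on C7 that carries the C8''–O ether, ring C the terminal phenol ring on C7'. In the 3,7-dioxabicyclo[3.3.0]octane core (ring B–C7–C8–C9, ring C–C7'–C8'–C9', ethers C7–O–C9' and C7'–O–C9) the fusion carbons C8' and C8 each carry one aryl carbinol carbon and one CH2O carbon, so they map onto the β- and α-carbons of a butenolide with C9 as carbonyl and C9' as acetal carbon.
2. Last disconnections: C7''–C8'' (auxiliary-controlled anti-aldol of a ring B aryloxyacetyl imide with the ring A aldehyde) and C8''–O (alkylation of the ring B phenol), so the erythro glycerol chain is added to a mono-protected furofuran.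
3. Furofuran: both tetrahydrofuran rings (C7–O–C9' and C7'–O–C9) are closed together by acid cyclodehydration of an open tetraol; this step fixes C7 and C7'.
4. Tetraol: from a trans,trans-3,4-disubstituted 5-menthyloxy-γ-lactone made in one flask from the 2-lithio-1,3-dithiane of ring C (C7'), (5S)-5-[(1S,2R,5S)-menthyloxy]furan-2(5H)-one (C9'–C8'–C8–C9) and the ring B aldehyde (C7), forming C7'–C8' and C8–C7.
5. Ring order: no ring forms in the key step; the two ether rings form in step 9; the acetal centre C9' controls C8' and C8 and is then reduced away with recovery of menthol.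

Key step: step 6

Remark: the ring C and ring A phenols are carried as triisopropylsilyl ethers (stable to n-BuLi, LiAlH4 and carbonate) and ring B as the allyl ether; C7 after step 6 and C7' after step 8 are expected as epimer mixtures that step 9 resets, so the SMILES of 14, 15 and 16 leave these two centres open.

**Route**

Step 1
Reactants: 1 furfural
Product: 3 5-hydroxyfuran-2(5H)-one (racemic), via furfural endoperoxide 2 (not isolated)
Conditions: O2, rose bengal disodium salt (C20H2Cl4I4Na2O5, cat.), MeOH, visible light, rt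
Reagents that add atoms: dioxygen O=O
Why: Dye-sensitised singlet-oxygen [4+2] cycloaddition to the furan gives the 2,5-endoperoxide, which methanol should fragment with loss of the formyl group as methyl formate (furfural photo-oxygenation); the hemiacetal carbon forms racemic and is labile.

Step 2
Reactants: 3 5-hydroxyfuran-2(5H)-one; 4 (+)-menthol
Product: 6 (5S)-5-[(1S,2R,5S)-menthyloxy]furan-2(5H)-one, via (5R)-epimeric acetal 5 (not isolated)
Conditions: camphor-10-sulfonic acid (C10H16O4S, cat.), toluene, reflux, Dean–Stark; crystallisation from petroleum ether, −20 °C; mother liquor re-equilibrated with the same acid and recrystallised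
Reagents that add atoms: none
Why: Acid-catalysed acetalisation gives both C5 epimers, and since the acetal centre epimerises under acid while the (5S)-(+)-menthyl diastereomer is the one expected to crystallise, crystallisation with recycling of the mother liquor should set C9' (crystallisation-driven diastereomer resolution).

Step 3
Reactants: 7 vanillin
Product: 8 3-methoxy-4-(triisopropylsilyloxy)benzaldehyde
Conditions: i-Pr3SiCl, imidazole, DMF, rt
Reagents that add atoms: chlorotriisopropylsilane CC(C)[Si](Cl)(C(C)C)C(C)C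
Why: Imidazole-promoted O-silylation of the phenol gives a hindered aryl silyl ether that should survive the later organolithium, hydride and carbonate steps; no stereocentre is involved.

Step 4
Reactants: 8 3-methoxy-4-(triisopropylsilyloxy)benzaldehyde; 9 propane-1,3-dithiol
Product: 10 2-[3-methoxy-4-(triisopropylsilyloxy)phenyl]-1,3-dithiane
Conditions: BF3·OEt2 (0.2 equiv), CH2Cl2, 0 °C to rt
Reagents that add atoms: none
Why: Lewis acid-catalysed dithioacetalisation of the aldehyde gives the 1,3-dithiane whose C2–H is acidified by two sulfur atoms and the aryl ring (Corey–Seebach acyl-anion precursor), and the aryl silyl ether tolerates these conditions.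

Step 5
Reactants: 7 vanillin
Product: 11 4-(allyloxy)-3-methoxybenzaldehyde
Conditions: allyl bromide, K2CO3, DMF, rt
Reagents that add atoms: allyl bromide C=CCBr
Why: Williamson O-allylation of the phenoxide gives an ether that is inert to organolithium, hydride and mild acid and is later removed by palladium without touching silyl ethers.

Step 6
Reactants: 10 2-[3-methoxy-4-(triisopropylsilyloxy)phenyl]-1,3-dithiane; 6 (5S)-5-[(1S,2R,5S)-menthyloxy]furan-2(5H)-one; 11 4-(allyloxy)-3-methoxybenzaldehyde
Product: 14 (3R,4S,5S)-3-[(4-allyloxy-3-methoxyphenyl)(hydroxy)methyl]-5-[(1S,2R,5S)-menthyloxy]-4-{2-[3-methoxy-4-(triisopropylsilyloxy)phenyl]-1,3-dithian-2-yl}dihydrofuran-2(3H)-one (trans,trans-lactone; C7 carbinol epimers), via 2-lithio-1,3-dithiane 12 (not isolated), via lithium lactone enolate 13 (not isolated)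
Conditions: n-BuLi, THF, −78 to −30 °C; 6, −78 °C; 11, −78 °C; aq. NH4Cl, −78 °C
Reagents that add atoms: none
Why: n-BuLi deprotonates C2 of dithiane 10 to the sulfur- and aryl-stabilised carbanion 12 (Corey–Seebach umpolung), which adds 1,4 to the butenolide at C8' to give the lithium lactone enolate 13; this enolate is then trapped at C8 by aldehyde 11 through a closed Zimmerman–Traxler aldol transition state, so that C7'–C8' and C8–C7 form in one flask. The closest known reaction type is the tandem conjugate addition of lithiated dithioacetals to chiral 5-alkoxybutenolides with aldol trapping of the enolate. No ring is closed, so no mode of closure applies, and the lactone ring with its acetal carbon C9' is carried through intact. C8' (S) is controlled by the acetal stereocentre C9', the nucleophile entering the face anti to the menthyloxy group; C8 is controlled by C8', the aldehyde entering anti to the bulky dithianyl group to give the trans,trans-lactone; C7 arises in the aldol, where the ring-locked E-enolate should favour the anti carbinol, but its configuration is not used because step 9 ionises it. The step needs 1,4- over 1,2-addition, which the soft delocalised aryl dithiane anion and the unhindered β-carbon should secure, and face selectivity at C8' and C8, which the C9' substituent and then the new C8' substituent secure in turn.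

Step 7
Reactants: 14 trans,trans-lactone
Product: 15 (3R,4S,5S)-3-[(4-allyloxy-3-methoxyphenyl)(hydroxy)methyl]-4-[3-methoxy-4-(triisopropylsilyloxy)benzoyl]-5-[(1S,2R,5S)-menthyloxy]dihydrofuran-2(3H)-one (C7 epimers)
Conditions: MeI, CaCO3, MeCN–H2O (9:1), 45 °C
Reagents that add atoms: water O
Why: S-Methylation turns the dithiane into a sulfonium leaving group and water hydrolyses the resulting thionium ion to the aryl ketone (alkylative dithioacetal hydrolysis), which avoids mercury and halonium reagents that would attack the allyl ether and should spare the silyl ether and the lactone acetal; no stereocentre is formed.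

Step 8
Reactants: 15 keto lactone
Product: 16 (2S,3S)-1-(4-allyloxy-3-methoxyphenyl)-2,3-bis(hydroxymethyl)-4-[3-methoxy-4-(triisopropylsilyloxy)phenyl]butane-1,4-diol (epimers at C7 and C7')
Conditions: LiAlH4, THF, 0 °C to rt; aq. NaOH work-up
Reagents that add atoms: none
Why: Hydride reduction of the ketone and of the γ-alkoxylactone, whose ring-opened hemiacetal alkoxide ejects menthoxide and is reduced on to the second CH2OH, should give the tetraol and return (+)-menthol; the new C7' carbinol forms without control and is reset in step 9.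

Step 9
Reactants: 16 tetraol
Product: 17 (1R,3aS,4R,6aS)-1-(4-allyloxy-3-methoxyphenyl)-4-[3-methoxy-4-(triisopropylsilyloxy)phenyl]tetrahydro-1H,3H-furo[3,4-c]furan [(7R,8S,7'R,8'S)-4-O-allyl-4'-O-triisopropylsilylpinoresinol]
Conditions: camphor-10-sulfonic acid (C10H16O4S, 0.1 equiv), 4 Å molecular sieves, CH2Cl2, 0 °C to rt
Reagents that add atoms: none
Why: Acid ionises both electron-rich benzylic carbinols to p-alkoxybenzyl cations that are captured 5-exo by the CH2OH group on the neighbouring carbon (C9'–OH at C7, C9–OH at C7') in a double SN1 cyclodehydration; the cis ring fusion follows from the fixed C8 and C8' centres, and each aryl group should settle kinetically on the exo face, trans to the adjacent fusion substituent, which sets C7 (R) and C7' (R) whatever their configuration in 16.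

Step 10
Reactants: 17 allyl silyl furofuran
Product: 18 (7R,8S,7'R,8'S)-4'-O-triisopropylsilylpinoresinol (ring B phenol free)
Conditions: Pd(PPh3)4 (5 mol %), morpholine, THF, rt
Reagents that add atoms: none
Why: Zerovalent palladium ionises the allyl aryl ether to a π-allyl complex that morpholine intercepts (Tsuji–Trost deallylation), which should free only the ring B phenol and leave the silyl ether and the benzylic ethers of the furofuran untouched.

Step 11
Reactants: 19 (S)-4-benzyloxazolidin-2-one
Product: 21 (S)-4-benzyl-3-(bromoacetyl)oxazolidin-2-one, via N-lithio oxazolidinone 20 (not isolated)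
Conditions: n-BuLi, THF, −78 °C; BrCH2COBr, −78 to 0 °C
Reagents that add atoms: bromoacetyl bromide O=C(Br)CBr
Why: N-Acylation of the lithiated oxazolidinone by the acid bromide, which at low temperature reacts at the acyl carbon much faster than at the CH2Br carbon.

Step 12
Reactants: 18 ring B phenol; 21 (S)-4-benzyl-3-(bromoacetyl)oxazolidin-2-one
Product: 22 (S)-4-benzyl-3-(aryloxyacetyl)oxazolidin-2-one (aryloxy = ring B oxygen of 18)
Conditions: K2CO3, acetone, rt
Reagents that add atoms: none
Why: Williamson etherification in which the phenoxide should displace the activated α-bromide by SN2 faster than it attacks the imide carbonyls, forming the C8''–O bond under conditions that leave the aryl triisopropylsilyl ether alone.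

Step 13
Reactants: 22 aryloxyacetyl imide; 8 3-methoxy-4-(triisopropylsilyloxy)benzaldehyde
Product: 24 (S)-4-benzyl-3-[(2R,3R)-2-(aryloxy)-3-hydroxy-3-(3-methoxy-4-triisopropylsilyloxyphenyl)propanoyl]oxazolidin-2-one (aryloxy as in 22; anti), via O-trimethylsilyl aldol ether 23 (not isolated)
Conditions: MgCl2 (0.2 equiv), Et3N, Me3SiCl, EtOAc, rt; then pyridinium p-toluenesulfonate (C12H13NO3S, cat.), MeOH, 0 °C
Reagents that add atoms: none
Why: Proposed new method: soft enolisation by triethylamine of the imide chelated to divalent magnesium through its two carbonyl groups (eased by the α-aryloxy group) should give the Z-enolate, which adds to the non-enolisable aldehyde 8 on the face away from the benzyl group of the chelated auxiliary and is turned over by O-silylation of the magnesium aldolate, the silyl ether 23 being cleaved in the acidic methanol work-up; the closest known reaction type is the MgCl2-catalysed anti-aldol of N-acyloxazolidinones with aromatic aldehydes (and, for the α-oxygenated enolate, anti-glycolate aldols of N-glycolyl imides), by analogy with which the (S)-benzyl auxiliary should set C8'' in the chelate-controlled sense and C7'' anti to it, (2R,3R) in 24 and (7''R,8''S) after step 14, the weakly basic aryl ether oxygen not being expected to disturb the imide chelate.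

Step 14
Reactants: 24 anti-aldol adduct
Product: 25 (7''R,8''S)-diol (the target with both phenols as triisopropylsilyl ethers)
Conditions: LiBH4, MeOH (1 equiv), THF, 0 °C
Reagents that add atoms: none
Why: Borohydride reduction of the exocyclic imide carbonyl (reductive removal of the oxazolidinone auxiliary) should give the C9'' primary alcohol and return 19 without touching C7'' or C8'', the low temperature guarding against retro-aldol.

Step 15
Reactants: 25 bis-silyl ether
Product: 26 (1R,2S)-1-(4-hydroxy-3-methoxyphenyl)-2-{4-[(1R,3aS,4R,6aS)-4-(4-hydroxy-3-methoxyphenyl)tetrahydro-1H,3H-furo[3,4-c]furan-1-yl]-2-methoxyphenoxy}propane-1,3-diol (target)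
Conditions: Bu4NF, AcOH (1:1), THF, 0 °C to rt
Reagents that add atoms: none
Why: Fluoride cleaves both aryl silyl ethers (desilylation) while the acetic acid buffer keeps the liberated p-hydroxybenzyl alcohol and the furofuran away from quinone methide chemistry, so all six stereocentres should be carried through unchanged.

**Compound list**

1 | furfural | O=Cc1ccco1 | starting material
2 | furfural 2,5-endoperoxide (2,3,7-trioxabicyclo[2.2.1]hept-5-ene-1-carbaldehyde, racemic) | O=CC12OOC(O1)C=C2 | intermediate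
3 | 5-hydroxyfuran-2(5H)-one (racemic) | OC1OC(=O)C=C1 | intermediate
4 | (+)-menthol, (1S,2R,5S) | CC(C)[C@H]1CC[C@H](C)C[C@@H]1O | starting material
5 | (5R)-5-[(1S,2R,5S)-menthyloxy]furan-2(5H)-one | CC(C)[C@H]1CC[C@H](C)C[C@@H]1O[C@@H]1OC(=O)C=C1 | intermediate
6 | (5S)-5-[(1S,2R,5S)-menthyloxy]furan-2(5H)-one | CC(C)[C@H]1CC[C@H](C)C[C@@H]1O[C@H]1OC(=O)C=C1 | intermediate
7 | vanillin | COc1cc(C=O)ccc1O | starting material
8 | 3-methoxy-4-(triisopropylsilyloxy)benzaldehyde | COc1cc(C=O)ccc1O[Si](C(C)C)(C(C)C)C(C)C | intermediate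
9 | propane-1,3-dithiol | SCCCS | starting material
10 | 2-[3-methoxy-4-(triisopropylsilyloxy)phenyl]-1,3-dithiane | COc1cc(C2SCCCS2)ccc1O[Si](C(C)C)(C(C)C)C(C)C | intermediate
11 | 4-(allyloxy)-3-methoxybenzaldehyde | C=CCOc1ccc(C=O)cc1OC | intermediate
12 | 2-lithio-2-[3-methoxy-4-(triisopropylsilyloxy)phenyl]-1,3-dithiane | COc1cc(C2([Li])SCCCS2)ccc1O[Si](C(C)C)(C(C)C)C(C)C | intermediate
13 | lithium enolate of the (4S,5S) conjugate adduct of 12 and 6 | CC(C)[C@H]1CC[C@H](C)C[C@@H]1O[C@H]1OC(O[Li])=C[C@@H]1C1(c2ccc(O[Si](C(C)C)(C(C)C)C(C)C)c(OC)c2)SCCCS1 | intermediate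
14 | (3R,4S,5S)-3-[(4-allyloxy-3-methoxyphenyl)(hydroxy)methyl]-5-[(1S,2R,5S)-menthyloxy]-4-{2-[3-methoxy-4-(triisopropylsilyloxy)phenyl]-1,3-dithian-2-yl}dihydrofuran-2(3H)-one, C7 epimers | CC(C)[C@H]1CC[C@H](C)C[C@@H]1O[C@H]1OC(=O)[C@@H](C(O)c2ccc(OCC=C)c(OC)c2)[C@@H]1C1(c2ccc(O[Si](C(C)C)(C(C)C)C(C)C)c(OC)c2)SCCCS1 | intermediate
15 | (3R,4S,5S)-3-[(4-allyloxy-3-methoxyphenyl)(hydroxy)methyl]-4-[3-methoxy-4-(triisopropylsilyloxy)benzoyl]-5-[(1S,2R,5S)-menthyloxy]dihydrofuran-2(3H)-one, C7 epimers | CC(C)[C@H]1CC[C@H](C)C[C@@H]1O[C@H]1OC(=O)[C@@H](C(O)c2ccc(OCC=C)c(OC)c2)[C@@H]1C(=O)c1ccc(O[Si](C(C)C)(C(C)C)C(C)C)c(OC)c1 | intermediate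
16 | (2S,3S)-1-(4-allyloxy-3-methoxyphenyl)-2,3-bis(hydroxymethyl)-4-[3-methoxy-4-(triisopropylsilyloxy)phenyl]butane-1,4-diol, epimers at C7 and C7' | C=CCOc1ccc(C(O)[C@H](CO)[C@@H](CO)C(O)c2ccc(O[Si](C(C)C)(C(C)C)C(C)C)c(OC)c2)cc1OC | intermediate
17 | (1R,3aS,4R,6aS)-1-(4-allyloxy-3-methoxyphenyl)-4-[3-methoxy-4-(triisopropylsilyloxy)phenyl]tetrahydro-1H,3H-furo[3,4-c]furan | C=CCOc1ccc([C@@H]2OC[C@@H]3[C@H]2CO[C@H]3c2ccc(O[Si](C(C)C)(C(C)C)C(C)C)c(OC)c2)cc1OC | intermediate
18 | 2-methoxy-4-{(1R,3aS,4R,6aS)-4-[3-methoxy-4-(triisopropylsilyloxy)phenyl]tetrahydro-1H,3H-furo[3,4-c]furan-1-yl}phenol | Oc1ccc([C@@H]2OC[C@@H]3[C@H]2CO[C@H]3c2ccc(O[Si](C(C)C)(C(C)C)C(C)C)c(OC)c2)cc1OC | intermediate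
19 | (S)-4-benzyloxazolidin-2-one | O=C1N[C@@H](Cc2ccccc2)CO1 | starting material
20 | N-lithio-(S)-4-benzyloxazolidin-2-one | [Li]N1[C@@H](Cc2ccccc2)COC1=O | intermediate
21 | (S)-4-benzyl-3-(bromoacetyl)oxazolidin-2-one | O=C(CBr)N1[C@@H](Cc2ccccc2)COC1=O | intermediate
22 | (S)-4-benzyl-3-(aryloxyacetyl)oxazolidin-2-one, aryloxy = ring B oxygen of 18 | O=C(COc1ccc([C@@H]2OC[C@@H]3[C@H]2CO[C@H]3c2ccc(O[Si](C(C)C)(C(C)C)C(C)C)c(OC)c2)cc1OC)N1[C@@H](Cc2ccccc2)COC1=O | intermediate
23 | O-trimethylsilyl ether of 24 at C7'' | O=C([C@H](Oc1ccc([C@@H]2OC[C@@H]3[C@H]2CO[C@H]3c2ccc(O[Si](C(C)C)(C(C)C)C(C)C)c(OC)c2)cc1OC)[C@H](O[Si](C)(C)C)c1ccc(O[Si](C(C)C)(C(C)C)C(C)C)c(OC)c1)N1[C@@H](Cc2ccccc2)COC1=O | intermediate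
24 | (S)-4-benzyl-3-[(2R,3R)-2-(aryloxy)-3-hydroxy-3-(3-methoxy-4-triisopropylsilyloxyphenyl)propanoyl]oxazolidin-2-one, aryloxy as in 22 | O=C([C@H](Oc1ccc([C@@H]2OC[C@@H]3[C@H]2CO[C@H]3c2ccc(O[Si](C(C)C)(C(C)C)C(C)C)c(OC)c2)cc1OC)[C@H](O)c1ccc(O[Si](C(C)C)(C(C)C)C(C)C)c(OC)c1)N1[C@@H](Cc2ccccc2)COC1=O | intermediate
25 | (7''R,8''S)-diol, the target with both phenols as triisopropylsilyl ethers | COc1cc([C@@H](O)[C@H](CO)Oc2ccc([C@@H]3OC[C@@H]4[C@H]3CO[C@H]4c3ccc(O[Si](C(C)C)(C(C)C)C(C)C)c(OC)c3)cc2OC)ccc1O[Si](C(C)C)(C(C)C)C(C)C | intermediate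
26 | (1R,2S)-1-(4-hydroxy-3-methoxyphenyl)-2-{4-[(1R,3aS,4R,6aS)-4-(4-hydroxy-3-methoxyphenyl)tetrahydro-1H,3H-furo[3,4-c]furan-1-yl]-2-methoxyphenoxy}propane-1,3-diol | COc1cc([C@@H](O)[C@H](CO)Oc2ccc([C@@H]3OC[C@@H]4[C@H]3CO[C@H]4c3ccc(O)c(OC)c3)cc2OC)ccc1O | target

**Step count and risks**

Total steps: 15. Longest linear sequence: 11 steps (1, 2, 6–10, 12–15; the vanillin branch 3, 4, 6–10, 12–15 is equally long).

Steps most likely to fail:

1. Step 13. The magnesium enolate may fail to turn over with the electron-rich aldehyde, or may add with low anti selectivity or in the other facial sense if the α-aryloxy group perturbs the chelate. The fallback uses known chemistry, sets out from 18 and returns at 26. (R)-4-Benzyloxazolidin-2-one is lithiated to the N-lithio oxazolidinone F1 and acylated with bromoacetyl bromide, as in step 11, to give (R)-4-benzyl-3-(bromoacetyl)oxazolidin-2-one F2. Alkylation of 18 with it (K2CO3, acetone) gives the (R)-aryloxyacetyl imide F3. Its boron Z-enolate (Bu2BOTf, i-Pr2NEt, CH2Cl2, −78 to 0 °C) adds to 8 in an Evans syn-aldol to give the (2R,3S) syn adduct F4, which has the right C8'' and the wrong C7'' configuration. LiBH4 then gives the threo diol F5, and t-BuMe2SiCl with imidazole masks the primary alcohol as the silyl ether F6. A Mitsunobu reaction with 4-nitrobenzoic acid (PPh3, diisopropyl azodicarboxylate, THF, 0 °C) inverts C7'' to give the 4-nitrobenzoate F7, K2CO3 in MeOH at 0 °C releases the erythro alcohol F8, and Bu4NF with AcOH gives 26.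

2. Step 6. Trapping of the enolate by the deactivated aldehyde may be outrun by proton transfer or by reversal of the aldol, so that only the 1,4-adduct is returned. The fallback separates the two bond formations, sets out from 10 and 6 and returns at 14. The conjugate addition is run alone and quenched with NH4Cl to give the (4S,5S) conjugate adduct F9. Its enolate is regenerated with LiN(i-Pr)2 in THF at −78 °C and transmetalated with ZnCl2 to the chlorozinc enolate F10 (not isolated), which is treated with 11 in a separate directed aldol to give 14.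

3. Step 9. With both benzylic carbinols ionising at once, closure between C7 and C7' to a 2,5-diaryltetrahydrofuran, or closure with an endo aryl group, may compete with the double exo closure. The fallback closes one ring at a time, sets out from 14 and returns at 17. LiAlH4 reduction of 14 with the dithiane kept gives the dithianyl triol F11. Camphor-10-sulfonic acid can then close only the C7–O–C9' ring, because C7 is the one benzylic carbinol, and gives the dithianyl tetrahydrofuran F12. MeI and CaCO3 in aqueous MeCN unmask the C7' ketone F13, which should rest largely as the bicyclic lactol with the C9 hydroxyl. NaBH4 gives the diol F14, and a second acid-catalysed closure forms the C7'–O–C9 ring to give 17.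

**Further compounds**

F1 | step 13 | N-lithio-(R)-4-benzyloxazolidin-2-one | [Li]N1[C@H](Cc2ccccc2)COC1=O
F2 | step 13 | (R)-4-benzyl-3-(bromoacetyl)oxazolidin-2-one | O=C(CBr)N1[C@H](Cc2ccccc2)COC1=O
F3 | step 13 | (R)-4-benzyl-3-(aryloxyacetyl)oxazolidin-2-one, aryloxy = ring B oxygen of 18 | O=C(COc1ccc([C@@H]2OC[C@@H]3[C@H]2CO[C@H]3c2ccc(O[Si](C(C)C)(C(C)C)C(C)C)c(OC)c2)cc1OC)N1[C@H](Cc2ccccc2)COC1=O
F4 | step 13 | (R)-4-benzyl-3-[(2R,3S)-2-(aryloxy)-3-hydroxy-3-(3-methoxy-4-triisopropylsilyloxyphenyl)propanoyl]oxazolidin-2-one (syn adduct) | O=C([C@H](Oc1ccc([C@@H]2OC[C@@H]3[C@H]2CO[C@H]3c2ccc(O[Si](C(C)C)(C(C)C)C(C)C)c(OC)c2)cc1OC)[C@@H](O)c1ccc(O[Si](C(C)C)(C(C)C)C(C)C)c(OC)c1)N1[C@H](Cc2ccccc2)COC1=O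
F5 | step 13 | (7''S,8''S)-threo diol, both phenols as triisopropylsilyl ethers | COc1cc([C@H](O)[C@H](CO)Oc2ccc([C@@H]3OC[C@@H]4[C@H]3CO[C@H]4c3ccc(O[Si](C(C)C)(C(C)C)C(C)C)c(OC)c3)cc2OC)ccc1O[Si](C(C)C)(C(C)C)C(C)C
F6 | step 13 | C9''-O-tert-butyldimethylsilyl ether of F5 | COc1cc([C@H](O)[C@H](CO[Si](C)(C)C(C)(C)C)Oc2ccc([C@@H]3OC[C@@H]4[C@H]3CO[C@H]4c3ccc(O[Si](C(C)C)(C(C)C)C(C)C)c(OC)c3)cc2OC)ccc1O[Si](C(C)C)(C(C)C)C(C)C
F7 | step 13 | (7''R,8''S)-C7'' 4-nitrobenzoate | COc1cc([C@@H](OC(=O)c2ccc(cc2)[N+](=O)[O-])[C@H](CO[Si](C)(C)C(C)(C)C)Oc2ccc([C@@H]3OC[C@@H]4[C@H]3CO[C@H]4c3ccc(O[Si](C(C)C)(C(C)C)C(C)C)c(OC)c3)cc2OC)ccc1O[Si](C(C)C)(C(C)C)C(C)C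
F8 | step 13 | (7''R,8''S)-erythro alcohol with C9''-O-tert-butyldimethylsilyl and two aryl triisopropylsilyl ethers | COc1cc([C@@H](O)[C@H](CO[Si](C)(C)C(C)(C)C)Oc2ccc([C@@H]3OC[C@@H]4[C@H]3CO[C@H]4c3ccc(O[Si](C(C)C)(C(C)C)C(C)C)c(OC)c3)cc2OC)ccc1O[Si](C(C)C)(C(C)C)C(C)C
F9 | step 6 | (4S,5S)-5-[(1S,2R,5S)-menthyloxy]-4-{2-[3-methoxy-4-(triisopropylsilyloxy)phenyl]-1,3-dithian-2-yl}dihydrofuran-2(3H)-one | CC(C)[C@H]1CC[C@H](C)C[C@@H]1O[C@H]1OC(=O)C[C@@H]1C1(c2ccc(O[Si](C(C)C)(C(C)C)C(C)C)c(OC)c2)SCCCS1
F10 | step 6 | chlorozinc enolate of F9 | CC(C)[C@H]1CC[C@H](C)C[C@@H]1O[C@H]1OC(O[Zn]Cl)=C[C@@H]1C1(c2ccc(O[Si](C(C)C)(C(C)C)C(C)C)c(OC)c2)SCCCS1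
F11 | step 9 | (2S,3S)-dithianyl triol from reduction of 14, C7 epimers | C=CCOc1ccc(C(O)[C@H](CO)[C@@H](CO)C2(c3ccc(O[Si](C(C)C)(C(C)C)C(C)C)c(OC)c3)SCCCS2)cc1OC
F12 | step 9 | 2-aryl-3-(hydroxymethyl)-4-(2-aryl-1,3-dithian-2-yl)tetrahydrofuran (C7–O–C9' ring closed) | C=CCOc1ccc([C@@H]2OC[C@@H](C3(c4ccc(O[Si](C(C)C)(C(C)C)C(C)C)c(OC)c4)SCCCS3)[C@H]2CO)cc1OC
F13 | step 9 | C7' ketone of F12 (open form of the bicyclic lactol) | C=CCOc1ccc([C@@H]2OC[C@@H](C(=O)c3ccc(O[Si](C(C)C)(C(C)C)C(C)C)c(OC)c3)[C@H]2CO)cc1OC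
F14 | step 9 | C7' carbinol diol from F13, C7' epimers | C=CCOc1ccc([C@@H]2OC[C@@H](C(O)c3ccc(O[Si](C(C)C)(C(C)C)C(C)C)c(OC)c3)[C@H]2CO)cc1OC
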